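# Design of a total synthesis of ebenfuran IV (24) with ring B built by cycloaddition

## The problem

The target (24, ebenfuran IV) is a flat, achiral 2-arylbenzofuran: ring A (C3a to C7a) is fused to the furan, and ring B hangs on the single C2–C1' bond. There is no stereocentre, so every selectivity question is one of position. Ring A carries three different neighbours, the C4 hydroxyl, the C5 3-methylbut-2-enyl (prenyl) chain and the C6 methoxyl. Its two oxygens must therefore be told apart, and the prenyl group must go to C5 and not to the free C7. Ring B is a resorcinol with the C2' oxygen methylated and the C4' oxygen free, a second pair of oxygens to differentiate. Three groups do not tolerate rough treatment: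

- the C3 aldehyde;
- the prenyl double bond, which acid closes onto the C4 hydroxyl and hydrogenation saturates;
- the two free phenols on electron-rich rings.

The prenyl group and the free phenols should therefore appear late and under neutral conditions. The key step rests on the substitution of ring B: OMe at C2' ortho and OH at C4' para to C1' is the pattern a 1,1-dimethoxy-3-siloxybuta-1,3-diene leaves when it adds to an alkyne and loses methanol, with C1' and C6' supplied by the alkyne. An ethynyl group on C2 is conjugated through C2=C3 with the C3 carbonyl, which makes its terminal carbon (the future C6') the electrophilic end and so fixes the orientation of the diene.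

## Retrosynthesis

**Prenyl group (24 ⇐ 23 ⇐ 21 ⇐ 20 ⇐ 18 + 19).** After removal of the C4' silyl ether (24 from 23), the C5–CH2 bond of the prenyl chain is cut. An aromatic Claisen rearrangement of the 1,1-dimethylallyl ether 21 is preferred to direct C-prenylation, which would have to choose between C5, C7 and oxygen. From the C4 oxygen the only ortho carbon that bears hydrogen is C5, because the other is the ring-fusion carbon C3a. Ether 21 comes from phenol 18 and the tertiary propargylic chloride 19 through alkyne 20 and a semihydrogenation. The forward steps require that C4–OH be the only free hydroxyl, so the C4' oxygen stays silylated until the end.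

**C4 oxygen (18 ⇐ 17).** The O–CH3 bond at C4 is cut. The C4 and C6 oxygens are distinguished only at this point, by a chelating boron halide held between the formyl oxygen and the peri methoxyl. Because 17 carries both ring A oxygens as methyl ethers, ring A can come from a symmetric, commercial phloroglucinol derivative. The step needs the aldehyde (a better ligand for boron than an ester) to be in place and the aryl silyl ether to be inert to the Lewis acid.

**Ring B (17 ⇐ 11 + 15), the key disconnection.** The bonds C1'–C2' and C5'–C6' are cut, which removes ring B and leaves alkyne 11 and diene 15. The neighbouring cut, C2–C1' by cross-coupling of iodide 8 with an arylboron reagent, is shorter in precedent and is kept as the fallback. The cycloaddition is chosen because it builds ring B from two-carbon units with both oxygens in place and already differentiated. Two choices strengthen the step from within: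

- The C3 carbon is raised to the aldehyde before the cycloaddition. A formyl group withdraws more strongly through C2=C3 than an ester, it is what the target needs, and the redox steps then fall on a simple iodide.
- The silyl group of the diene is triisopropylsilyl, so that the enol ether is carried into the arene as the protecting group that steps 10 to 13 require, and a separate protection step is saved.

**Diene (15 ⇐ 14 ⇐ 12 + 13).** The O–Si bond and then the C2–C3 bond of the diene are cut. C-Acylation of ketene acetal 12 with acid chloride 13 gives enone 14, whose only enolisable protons are those of the methyl group, so silylation can give a single diene.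

**Alkyne (11 ⇐ 10 ⇐ 8 + 9).** The C2–C(sp) bond is cut. A Sonogashira coupling of iodide 8 with silylalkyne 9 and removal of the silyl group deliver 11. The ortho formyl group activates the C2–I bond.

**Oxidation level and halogen (8 ⇐ 7 ⇐ 6 ⇐ 4).** The aldehyde is traced back through alcohol 7 to ester 6, and the C2–I bond to ester 4. The ester is needed at this stage because it directs and survives deprotonation at C2 (through 5), which an aldehyde would not.

**Furan ring (4 ⇐ 1 + 2).** The O1–C2 and C2–C3 bonds are cut, and the aryl–carbonyl bond of 1 is shifted to become C3–C3a. Acid-catalysed annulation of salicylaldehyde 1 with diazo ester 2 forms the furan ring with the C3 ester in one operation from two commercial compounds.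

## Roads not taken

**Alternative 1:** The cut is O1–C7a of the furan. In the forward direction enaminone A2, which carries the 2-bromo-4,6-dimethoxyphenyl group on its α-carbon and ring B on its carbonyl carbon, is cyclised with CuI, 1,10-phenanthroline and K3PO4. The enaminone oxygen displaces bromide on ring A, and the iminium ion left at C3 is hydrolysed to the aldehyde, giving A1.

- Merits: Ullmann-type C–O coupling is established chemistry. The aldehyde arrives at the right oxidation level with no redox steps. Both rings come from plain aromatic building blocks. A1 is the tosylate counterpart of 17 and would be reached in fewer steps.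
- Weak points: the bromide sits between the enaminone carbon and a methoxyl on a very electron-rich ring, an unfavourable case for copper insertion. The tosylate must survive the Lewis-acid demethylation and then be removed by base or a reducing metal in the presence of aldehyde, prenyl group and chelated phenol, which is harsher than buffered fluoride. The ring A endgame is unchanged.
- Comparison: in precedent and in step count up to the common intermediate, Alternative 1 is the better road. The chosen plan sets three things against it: ring B is made with a freely chosen silyl ether; its one speculative step comes early, after cheap steps; and its fallback starts from iodide 8, which is already on the route.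

**Alternative 2:** The cut is C2–C1', made intramolecular by an ester tether. Aryl ester A4, whose acyl part is the benzofuran-3-carboxylate core of 4, is cyclised with Pd(OAc)2, PPh3 and K2CO3 by arylation of the C2–H bond to the coumestan A3.

- Merits: no halogen and no alkyne are needed at C2. The tether guarantees C2 selectivity. The C2' oxygen is distinguished from C4' by being the lactone oxygen.
- Weak points: the lactone must be taken apart again by reduction to a phenol and a primary alcohol, selective O-methylation at C2' beside an acid-sensitive benzylic alcohol, and reoxidation to the aldehyde. The aryl ester is exposed to carbonate at high temperature. The tosylate has the drawbacks noted for Alternative 1.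
- Comparison: the key step of Alternative 2 is safer than the cycloaddition, and it saves the three steps from 6 to 11 that install the alkyne. The chosen plan sets against it that nothing at C3 or C2' needs adjusting after the key step, so the totals come out close, and that the silyl ether leaves more gently than the tosylate.

**Alternative 3:** The cut goes through ring A (C7–C7a, C4–C5, C6–C7, C3a–C4). Furyl diazoketone A6 is irradiated and then heated with ynol ether A7. A Wolff rearrangement, a (2+2) cycloaddition, a four-electron ring opening and a six-electron closure onto the furan give phenol A5.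

- Merits: the C4 hydroxyl, the C5 prenyl group and the C6 methoxyl are set in one step with positions fixed by the mechanism. This removes the demethylation and the three-step prenyl transfer, and on ring A it is the more convergent and the more regiosecure plan.
- Weak points: A6 is a trisubstituted furan carrying ring B, an ester and a diazoketone, and needs a multistep synthesis of its own, with ring B brought in by a coupling. A7 is a volatile, acid-labile ynol ether. The step is photochemical. Afterwards the ester must be reduced and reoxidised in the presence of the free chelated phenol and the prenyl group.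
- Comparison: Alternative 3 is better in step economy and regiocontrol on ring A. The chosen plan sets against it commercial starting materials, purely thermal operations, and an ester-to-aldehyde adjustment that is finished before any sensitive group is present.

Key step: step 9

## Route

Remark: 3 and 22 form as racemates (3 also as a mixture of diastereomers) and are not isolated. No isolated compound has a stereocentre, so all SMILES are written without stereodescriptors.

Step 1
Reactants: 1 2-hydroxy-4,6-dimethoxybenzaldehyde; 2 ethyl diazoacetate
Product: 4 ethyl 4,6-dimethoxy-1-benzofuran-3-carboxylate, via cyclic hemiacetal 3 (not isolated)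
Conditions: HBF4·OEt2 (cat.), CH2Cl2, rt; then conc. H2SO4, rt
Reagents that add atoms: none
Why: Acid-catalysed addition of the diazo ester to the aldehyde with 1,2-aryl shift and loss of nitrogen (Roskamp-type homologation) gives an α-formyl arylacetate, which the ortho phenol traps as hemiacetal 3; sulfuric acid dehydrates 3 to the furan. The electron-rich aryl group is a good migrating group.

Step 2
Reactants: 4 ethyl 4,6-dimethoxy-1-benzofuran-3-carboxylate
Product: 6 ethyl 2-iodo-4,6-dimethoxy-1-benzofuran-3-carboxylate, via 2-lithiobenzofuran ester 5 (not isolated)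
Conditions: LiN(i-Pr)2, THF, −78 °C; then I2, −78 °C to rt
Reagents that add atoms: iodine, II
Why: Directed metalation and iodination: C2–H, α to the ring oxygen and ortho to the ester, is by far the most acidic C–H bond, and the amide base does not add to the ester at −78 °C. Electrophilic iodination would instead attack ring A, so the deprotonation route is used.

Step 3
Reactants: 6 ethyl 2-iodo-4,6-dimethoxy-1-benzofuran-3-carboxylate
Product: 7 (2-iodo-4,6-dimethoxy-1-benzofuran-3-yl)methanol
Conditions: i-Bu2AlH, CH2Cl2, −78 °C; then aq. potassium sodium tartrate
Reagents that add atoms: none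
Why: Hydride reduction of the ester to the primary alcohol; the C–I bond is inert to i-Bu2AlH at low temperature. The electron-rich heterobenzylic alcohol is kept away from acid and oxidised directly.

Step 4
Reactants: 7 (2-iodo-4,6-dimethoxy-1-benzofuran-3-yl)methanol
Product: 8 2-iodo-4,6-dimethoxy-1-benzofuran-3-carbaldehyde
Conditions: MnO2, CH2Cl2, rt
Reagents that add atoms: none
Why: MnO2 oxidation of an activated (heterobenzylic) alcohol under neutral conditions stops cleanly at the aldehyde.

Step 5
Reactants: 8 2-iodo-4,6-dimethoxy-1-benzofuran-3-carbaldehyde; 9 ethynyltrimethylsilane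
Product: 10 4,6-dimethoxy-2-[(trimethylsilyl)ethynyl]-1-benzofuran-3-carbaldehyde
Conditions: Pd(PPh3)2Cl2 (cat.), CuI (cat.), Et3N, THF, rt
Reagents that add atoms: none
Why: Sonogashira coupling; the C2–I bond next to the formyl group adds readily to zerovalent palladium, so the coupling should run at room temperature without touching the aldehyde.

Step 6
Reactants: 10 4,6-dimethoxy-2-[(trimethylsilyl)ethynyl]-1-benzofuran-3-carbaldehyde
Product: 11 2-ethynyl-4,6-dimethoxy-1-benzofuran-3-carbaldehyde
Conditions: K2CO3 (cat.), MeOH/THF, 0 °C
Reagents that add atoms: none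
Why: Methoxide-mediated protodesilylation of the alkynylsilane, routine for ortho-alkynyl aryl aldehydes; catalytic base, low temperature and short contact keep methanol from adding to the alkyne, and 11 is used promptly.

Step 7
Reactants: 12 1,1-dimethoxyethene; 13 acetyl chloride
Product: 14 4,4-dimethoxybut-3-en-2-one
Conditions: pyridine, Et2O, 0 °C to rt
Reagents that add atoms: none
Why: C-Acylation of a ketene acetal: the nucleophilic CH2 carbon attacks the acylpyridinium ion and loss of a proton restores the ketene acetal double bond. Pyridine is used in place of a stronger amine to avoid ketene formation from the acid chloride.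

Step 8
Reactants: 14 4,4-dimethoxybut-3-en-2-one
Product: 15 1,1-dimethoxy-3-[(triisopropylsilyl)oxy]buta-1,3-diene
Conditions: i-Pr3SiOTf, Et3N, Et2O, 0 °C to rt
Reagents that add atoms: triisopropylsilyl trifluoromethanesulfonate, CC(C)[Si](OS(=O)(=O)C(F)(F)F)(C(C)C)C(C)C
Why: Soft enolisation and O-silylation of a methyl ketone with a silyl triflate and an amine, the standard entry to 2-siloxybuta-1,3-dienes; only the methyl group has enolisable protons, so one diene forms. The product is moisture-sensitive and is distilled and used directly.

Step 9
Reactants: 11 2-ethynyl-4,6-dimethoxy-1-benzofuran-3-carbaldehyde; 15 1,1-dimethoxy-3-[(triisopropylsilyl)oxy]buta-1,3-diene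
Product: 17 4,6-dimethoxy-2-{2-methoxy-4-[(triisopropylsilyl)oxy]phenyl}-1-benzofuran-3-carbaldehyde, via cyclohexadiene cycloadduct 16 (not isolated)
Conditions: 15 (3 equiv), PhMe, 110 °C, sealed tube; then SiO2
Reagents that add atoms: none
Why: Proposed new method: the closest known reaction type is the Diels–Alder reaction of 1,1-dialkoxy-3-siloxybuta-1,3-dienes with acetylenic esters and ketones, which gives resorcinol monoethers after loss of alcohol; what is new is that the alkyne of 11 is activated only as a vinylogous ynal through the furan C2=C3 bond. The diene is most nucleophilic at its CH2 terminus, because the cation that develops there is a siloxy-substituted dialkoxycarbenium ion, and the terminal alkyne carbon of 11 is the δ-position of the enynal O=CH–C3=C2–C≡CH, the site at which soft nucleophiles add to 2-en-4-ynoyl systems. The CH2 terminus therefore bonds to the terminal alkyne carbon (C5'–C6') and the acetal carbon to the alkyne carbon on C2 (C1'–C2'). Ring B closes by an intermolecular (4+2) cycloaddition, concerted but asynchronous or at the limit stepwise through a zwitterion that collapses at the acetal carbon, to give cyclohexa-1,4-diene 16. 16 is a doubly allylic ketal that ionises to a methoxy-substituted arenium ion and loses a C5' proton, so methanol is expelled on heating or on silica and the benzene ring forms. The acetal carbon keeps one methoxyl as C2'–OMe and the silyl enol ether is carried into the arene as the C4' triisopropylsilyl ether, the protecting group needed in steps 10 to 13. No stereocentre is formed. The step needs regioselectivity, secured by the polarity match just described (OMe ortho and OSi para to C2), and site selectivity for the alkyne over the aldehyde and the furan C2=C3 bond, secured by the absence of any Lewis acid, by the vinylogous-formate character of the C3 aldehyde and by the full substitution of C2=C3.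

Step 10
Reactants: 17 4,6-dimethoxy-2-{2-methoxy-4-[(triisopropylsilyl)oxy]phenyl}-1-benzofuran-3-carbaldehyde
Product: 18 4-hydroxy-6-methoxy-2-{2-methoxy-4-[(triisopropylsilyl)oxy]phenyl}-1-benzofuran-3-carbaldehyde
Conditions: BCl3, CH2Cl2, −78 to 0 °C; then H2O
Reagents that add atoms: none
Why: Chelation-directed ether cleavage: boron is held between the formyl oxygen and the peri C4 methoxyl, and chloride removes that methyl group. The C6 methoxyl has no carbonyl partner, the C2' methoxyl would need a larger and less favourable chelate, and the aryl triisopropylsilyl ether is inert to BCl3 at low temperature.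

Step 11
Reactants: 18 4-hydroxy-6-methoxy-2-{2-methoxy-4-[(triisopropylsilyl)oxy]phenyl}-1-benzofuran-3-carbaldehyde; 19 3-chloro-3-methylbut-1-yne
Product: 20 6-methoxy-2-{2-methoxy-4-[(triisopropylsilyl)oxy]phenyl}-4-[(2-methylbut-3-yn-2-yl)oxy]-1-benzofuran-3-carbaldehyde
Conditions: CuCl2·2H2O (cat.), DBU, MeCN, 0 °C to rt
Reagents that add atoms: none
Why: Copper-catalysed propargylic etherification: the DBU phenoxide attacks the copper-bound propargylic electrophile derived from the tertiary chloride at its tertiary carbon. C4–OH is the only free hydroxyl, and the triisopropylsilyl ether tolerates anhydrous DBU.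

Step 12
Reactants: 20 6-methoxy-2-{2-methoxy-4-[(triisopropylsilyl)oxy]phenyl}-4-[(2-methylbut-3-yn-2-yl)oxy]-1-benzofuran-3-carbaldehyde
Product: 21 6-methoxy-2-{2-methoxy-4-[(triisopropylsilyl)oxy]phenyl}-4-[(2-methylbut-3-en-2-yl)oxy]-1-benzofuran-3-carbaldehyde
Conditions: H2 (1 atm), Pd/CaCO3 poisoned with Pb(OAc)2 (Lindlar catalyst), quinoline, EtOAc, rt
Reagents that add atoms: none
Why: Lindlar semihydrogenation of the terminal alkyne; the poisoned catalyst and quinoline stop at the alkene and leave the aldehyde and the benzofuran untouched.

Step 13
Reactants: 21 6-methoxy-2-{2-methoxy-4-[(triisopropylsilyl)oxy]phenyl}-4-[(2-methylbut-3-en-2-yl)oxy]-1-benzofuran-3-carbaldehyde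
Product: 23 4-hydroxy-6-methoxy-2-{2-methoxy-4-[(triisopropylsilyl)oxy]phenyl}-5-(3-methylbut-2-en-1-yl)-1-benzofuran-3-carbaldehyde, via ortho-dienone 22 (not isolated)
Conditions: PhMe, 110 °C
Reagents that add atoms: none
Why: Aromatic Claisen rearrangement: the [3,3] shift delivers the CH2 terminus of the allyl unit to C5, the only ortho carbon that bears hydrogen, and dienone 22 tautomerises to the phenol. Allylic inversion turns the 1,1-dimethylallyl ether into the 3-methylbut-2-enyl chain, and the gem-dimethyl group lowers the temperature needed.

Step 14
Reactants: 23 4-hydroxy-6-methoxy-2-{2-methoxy-4-[(triisopropylsilyl)oxy]phenyl}-5-(3-methylbut-2-en-1-yl)-1-benzofuran-3-carbaldehyde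
Product: 24 4-hydroxy-2-(4-hydroxy-2-methoxyphenyl)-6-methoxy-5-(3-methylbut-2-en-1-yl)-1-benzofuran-3-carbaldehyde
Conditions: Bu4NF, AcOH, THF, 0 °C
Reagents that add atoms: none
Why: Fluoride cleavage of the aryl silyl ether; acetic acid buffers the phenoxides so that the aldehyde and the prenyl phenol are not exposed to strong base.

## Compound list

1 | 2-hydroxy-4,6-dimethoxybenzaldehyde | COc1cc(O)c(C=O)c(OC)c1 | starting material
2 | ethyl diazoacetate | CCOC(=O)C=[N+]=[N-] | starting material
3 | ethyl 2-hydroxy-4,6-dimethoxy-2,3-dihydro-1-benzofuran-3-carboxylate (racemic, mixture of diastereomers) | CCOC(=O)C1C(O)Oc2cc(OC)cc(OC)c12 | intermediate (not isolated)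
4 | ethyl 4,6-dimethoxy-1-benzofuran-3-carboxylate | CCOC(=O)c1coc2cc(OC)cc(OC)c12 | intermediate
5 | ethyl 2-lithio-4,6-dimethoxy-1-benzofuran-3-carboxylate | CCOC(=O)c1c([Li])oc2cc(OC)cc(OC)c12 | intermediate (not isolated)
6 | ethyl 2-iodo-4,6-dimethoxy-1-benzofuran-3-carboxylate | CCOC(=O)c1c(I)oc2cc(OC)cc(OC)c12 | intermediate
7 | (2-iodo-4,6-dimethoxy-1-benzofuran-3-yl)methanol | OCc1c(I)oc2cc(OC)cc(OC)c12 | intermediate
8 | 2-iodo-4,6-dimethoxy-1-benzofuran-3-carbaldehyde | O=Cc1c(I)oc2cc(OC)cc(OC)c12 | intermediate
9 | ethynyltrimethylsilane | C#C[Si](C)(C)C | starting material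
10 | 4,6-dimethoxy-2-[(trimethylsilyl)ethynyl]-1-benzofuran-3-carbaldehyde | O=Cc1c(C#C[Si](C)(C)C)oc2cc(OC)cc(OC)c12 | intermediate
11 | 2-ethynyl-4,6-dimethoxy-1-benzofuran-3-carbaldehyde | O=Cc1c(C#C)oc2cc(OC)cc(OC)c12 | intermediate
12 | 1,1-dimethoxyethene | C=C(OC)OC | starting material
13 | acetyl chloride | CC(=O)Cl | starting material
14 | 4,4-dimethoxybut-3-en-2-one | CC(=O)C=C(OC)OC | intermediate
15 | 1,1-dimethoxy-3-[(triisopropylsilyl)oxy]buta-1,3-diene | COC(OC)=CC(=C)O[Si](C(C)C)(C(C)C)C(C)C | intermediate
16 | 2-{6,6-dimethoxy-4-[(triisopropylsilyl)oxy]cyclohexa-1,4-dien-1-yl}-4,6-dimethoxy-1-benzofuran-3-carbaldehyde | O=Cc1c(C2=CCC(O[Si](C(C)C)(C(C)C)C(C)C)=CC2(OC)OC)oc2cc(OC)cc(OC)c12 | intermediate (not isolated)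
17 | 4,6-dimethoxy-2-{2-methoxy-4-[(triisopropylsilyl)oxy]phenyl}-1-benzofuran-3-carbaldehyde | O=Cc1c(-c2ccc(O[Si](C(C)C)(C(C)C)C(C)C)cc2OC)oc2cc(OC)cc(OC)c12 | intermediate
18 | 4-hydroxy-6-methoxy-2-{2-methoxy-4-[(triisopropylsilyl)oxy]phenyl}-1-benzofuran-3-carbaldehyde | O=Cc1c(-c2ccc(O[Si](C(C)C)(C(C)C)C(C)C)cc2OC)oc2cc(OC)cc(O)c12 | intermediate
19 | 3-chloro-3-methylbut-1-yne | CC(C)(Cl)C#C | starting material
20 | 6-methoxy-2-{2-methoxy-4-[(triisopropylsilyl)oxy]phenyl}-4-[(2-methylbut-3-yn-2-yl)oxy]-1-benzofuran-3-carbaldehyde | O=Cc1c(-c2ccc(O[Si](C(C)C)(C(C)C)C(C)C)cc2OC)oc2cc(OC)cc(OC(C)(C)C#C)c12 | intermediate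
21 | 6-methoxy-2-{2-methoxy-4-[(triisopropylsilyl)oxy]phenyl}-4-[(2-methylbut-3-en-2-yl)oxy]-1-benzofuran-3-carbaldehyde | O=Cc1c(-c2ccc(O[Si](C(C)C)(C(C)C)C(C)C)cc2OC)oc2cc(OC)cc(OC(C)(C)C=C)c12 | intermediate
22 | 6-methoxy-2-{2-methoxy-4-[(triisopropylsilyl)oxy]phenyl}-5-(3-methylbut-2-en-1-yl)-4-oxo-4,5-dihydro-1-benzofuran-3-carbaldehyde (racemic at C5) | O=CC1=C(c2ccc(O[Si](C(C)C)(C(C)C)C(C)C)cc2OC)OC2=C1C(=O)C(CC=C(C)C)C(OC)=C2 | intermediate (not isolated)
23 | 4-hydroxy-6-methoxy-2-{2-methoxy-4-[(triisopropylsilyl)oxy]phenyl}-5-(3-methylbut-2-en-1-yl)-1-benzofuran-3-carbaldehyde | O=Cc1c(-c2ccc(O[Si](C(C)C)(C(C)C)C(C)C)cc2OC)oc2cc(OC)c(CC=C(C)C)c(O)c12 | intermediate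
24 | 4-hydroxy-2-(4-hydroxy-2-methoxyphenyl)-6-methoxy-5-(3-methylbut-2-en-1-yl)-1-benzofuran-3-carbaldehyde | COc1cc(O)ccc1-c1oc2cc(OC)c(CC=C(C)C)c(O)c2c1C=O | target

## Step count and least certain steps

Total: 14 steps. Longest linear sequence: 12 steps (steps 1 to 6 and 9 to 14, from 1). The diene branch (steps 7 and 8) joins at step 9.

**Step 9 (key step, proposed new method).** The most likely failure is that the cycloaddition is slower than thermal decay of the diene, because the ring oxygen O1 and the two ring A methoxyls feed electron density into the formyl acceptor and blunt the alkyne. The second is addition of the diene to the aldehyde carbonyl instead of the alkyne. The fallback makes the C2–C1' bond by known cross-coupling. It sets out from iodide 8. Commercial 4-bromo-3-methoxyphenol is borylated (bis(pinacolato)diboron, Pd(dppf)Cl2, KOAc, dioxane, 80 °C) to 3-methoxy-4-(4,4,5,5-tetramethyl-1,3,2-dioxaborolan-2-yl)phenol F1. Suzuki–Miyaura coupling of 8 with F1 (Pd(dppf)Cl2, K2CO3, dioxane/H2O, 80 °C) should give 2-(4-hydroxy-2-methoxyphenyl)-4,6-dimethoxy-1-benzofuran-3-carbaldehyde F2. Silylation of F2 (i-Pr3SiCl, imidazole, DMF) returns to the route at 17.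

**Step 10.** The likely failures are loss of the aryl silyl ether under the Lewis acid and cleavage of a second methyl ether, since the chelate between the formyl group and the C4 methoxyl is seven-membered and discriminates less sharply than the usual six-membered one. The fallback takes the silyl ether out of the step. It sets out from 17, which is desilylated (Bu4NF, AcOH, THF) to the free C4' phenol, 2-(4-hydroxy-2-methoxyphenyl)-4,6-dimethoxy-1-benzofuran-3-carbaldehyde F2. BCl3 then acts on the phenol (bound as its borate) to give 4-hydroxy-2-(4-hydroxy-2-methoxyphenyl)-6-methoxy-1-benzofuran-3-carbaldehyde F3. One equivalent of i-Pr3SiCl with imidazole silylates the unhindered, non-chelated C4' hydroxyl in preference to the hydrogen-bonded C4 hydroxyl and comes back at 18.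

**Step 11.** The likely failure is slow or incomplete O-alkylation, because the C4 phenoxide is hydrogen-bonded to the formyl group and crowded by it, and a tertiary electrophile is demanding. Prolonged exposure to DBU also risks transfer of the silyl group between phenoxides. The fallback replaces the copper propargylation and the hydrogenation by one palladium-catalysed allylic etherification (Tsuji–Trost type). It sets out from 18. 2-Methylbut-3-en-2-ol is converted with n-BuLi and di-tert-butyl dicarbonate into tert-butyl 2-methylbut-3-en-2-yl carbonate F4. With Pd(PPh3)4 in THF at 0 °C, 18 and F4 should give the branched 1,1-dimethylallyl ether directly, returning to the route at 21 and bypassing 20.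

**Step 13.** The likely failures are ionisation of the tertiary allylic ether with loss of the allyl group (return to 18), migration by way of C3a to C7, and acid-promoted closure of the new prenyl group onto the C4 hydroxyl. The fallback moves the prenyl group by a 1,3-shift in place of the [3,3] shift. It sets out from 18, which is O-alkylated with 1-bromo-3-methylbut-2-ene (K2CO3, DMF) to 6-methoxy-2-{2-methoxy-4-[(triisopropylsilyl)oxy]phenyl}-4-[(3-methylbut-2-en-1-yl)oxy]-1-benzofuran-3-carbaldehyde F5. Heating F5 with magnesium silicate MgSiO3 (Florisil) in toluene should transfer the prenyl group from oxygen to the ortho carbon C5 and come back at 23.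

## Further compounds

F1 | step 9 | 3-methoxy-4-(4,4,5,5-tetramethyl-1,3,2-dioxaborolan-2-yl)phenol | COc1cc(O)ccc1B1OC(C)(C)C(C)(C)O1
F2 | step 9 | 2-(4-hydroxy-2-methoxyphenyl)-4,6-dimethoxy-1-benzofuran-3-carbaldehyde | O=Cc1c(-c2ccc(O)cc2OC)oc2cc(OC)cc(OC)c12
F3 | step 10 | 4-hydroxy-2-(4-hydroxy-2-methoxyphenyl)-6-methoxy-1-benzofuran-3-carbaldehyde | O=Cc1c(-c2ccc(O)cc2OC)oc2cc(OC)cc(O)c12
F4 | step 11 | tert-butyl 2-methylbut-3-en-2-yl carbonate | C=CC(C)(C)OC(=O)OC(C)(C)C
F5 | step 13 | 6-methoxy-2-{2-methoxy-4-[(triisopropylsilyl)oxy]phenyl}-4-[(3-methylbut-2-en-1-yl)oxy]-1-benzofuran-3-carbaldehyde | O=Cc1c(-c2ccc(O[Si](C(C)C)(C(C)C)C(C)C)cc2OC)oc2cc(OC)cc(OCC=C(C)C)c12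
A1 | alternative 1 | 4-(3-formyl-4,6-dimethoxy-1-benzofuran-2-yl)-3-methoxyphenyl 4-methylbenzenesulfonate | O=Cc1c(-c2ccc(OS(=O)(=O)c3ccc(C)cc3)cc2OC)oc2cc(OC)cc(OC)c12
A2 | alternative 1 | 4-[2-(2-bromo-4,6-dimethoxyphenyl)-3-(dimethylamino)prop-2-enoyl]-3-methoxyphenyl 4-methylbenzenesulfonate (alkene geometry not specified) | CN(C)C=C(c1c(Br)cc(OC)cc1OC)C(=O)c1ccc(OS(=O)(=O)c2ccc(C)cc2)cc1OC
A3 | alternative 2 | 7,9-dimethoxy-6-oxo-6H-[1]benzofuro[3,2-c]chromen-3-yl 4-methylbenzenesulfonate | COc1cc(OC)c2c3c(oc2c1)-c1ccc(OS(=O)(=O)c2ccc(C)cc2)cc1OC3=O
A4 | alternative 2 | 2-bromo-5-{[(4-methylphenyl)sulfonyl]oxy}phenyl 4,6-dimethoxy-1-benzofuran-3-carboxylate | COc1cc(OC)c2c(C(=O)Oc3cc(OS(=O)(=O)c4ccc(C)cc4)ccc3Br)coc2c1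
A5 | alternative 3 | methyl 4-hydroxy-6-methoxy-2-{2-methoxy-4-[(triisopropylsilyl)oxy]phenyl}-5-(3-methylbut-2-en-1-yl)-1-benzofuran-3-carboxylate | COC(=O)c1c(-c2ccc(O[Si](C(C)C)(C(C)C)C(C)C)cc2OC)oc2cc(OC)c(CC=C(C)C)c(O)c12
A6 | alternative 3 | methyl 5-(2-diazoacetyl)-2-{2-methoxy-4-[(triisopropylsilyl)oxy]phenyl}furan-3-carboxylate | COC(=O)c1cc(C(=O)C=[N+]=[N-])oc1-c1ccc(O[Si](C(C)C)(C(C)C)C(C)C)cc1OC
A7 | alternative 3 | 1-methoxy-5-methylhex-4-en-1-yne | COC#CCC=C(C)C
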